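**Plan**

1. Locants are those of the cassane skeleton: ring A = C1–C5 and C10, ring B = C5–C10, ring C = C8, C9, C11, C13, C14; C12 is the lactone carbonyl, C15/C16 the oxirane carbons, C17 the ester carbon; α is the face of the C5 oxygen, β that of the C10 methyl.
2. Cuts, in retrosynthetic order: the oxirane (C15–O–C16) and the lactone O–C16 bond (back to a C13 allyl group and a C12 ester); ring C at C8–C14 and C11–C13 (C12–C13–C14–C17 is a malate unit); ring B at C8=C9 (aldol); ring A at C5–C10 (1,2-shift); the C5–C6 allyl bond.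
3. Forward order: a cyclopentane holding C1–C5 → ring A by one-carbon ring expansion → ring B by aldol condensation → ring C by alkylation with an (R)-malate dianion and an enolate SN2 closure → enol lactone → oxirane.
4. Enabling feature: in ring A the quaternary C10 sits between oxygenated C1 and the oxygenated tertiary C5 and carries C9, so C1(O)–C10–C9(O) is an aldol pattern. A cyclopentanol epoxide (C1 carbinol, C10–C9 oxirane) can therefore shift its ring bond C1–C5 onto C10, inserting C10 into the ring and fixing it against C5, and the C9 oxygen can then pass a hydride to C1.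
5. Stereochemistry: C5 from a palladium-catalysed asymmetric allylation; C1 and C10 relayed from it (Felkin addition, directed epoxidation, stereospecific shift, anti hydride transfer); C9 and C8 from α-face hydride delivery and equatorial alkylation; C13/C14 bought as (R)-malic ester (Fráter–Seebach alkylations, SN2 inversion); C7 from a C5-hydroxyl-directed reduction; C15/C16 from an anti bromohydrin closed to the oxirane.

Key step: step 6

**Route**

Step 1
Reactants: 1 2-hydroxy-3-methylcyclopent-2-en-1-one (cyclotene)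
Product: 2 2-[(tert-butyldimethylsilyl)oxy]-3-methylcyclopent-2-en-1-one
Conditions: TBSCl, imidazole, DMF, 23 °C
Reagents that add atoms: tert-butyldimethylsilyl chloride, CC(C)(C)[Si](C)(C)Cl
Why: O-silylation of the enolised 1,2-diketone should give the silyl enol ether cleanly; no stereocentre is formed.

Step 2
Reactants: 2 2-[(tert-butyldimethylsilyl)oxy]-3-methylcyclopent-2-en-1-one
Product: 4 allyl 2-[(tert-butyldimethylsilyl)oxy]-3,3-dimethylcyclopent-1-en-1-yl carbonate, via lithium enolate 3 (not isolated)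
Conditions: Me2CuLi (from MeLi and CuI), Et2O/THF, −78 → −30 °C; then ClCO2CH2CH=CH2, −78 °C
Reagents that add atoms: lithium dimethylcuprate, [Li+].C[Cu-]C; allyl chloroformate, C=CCOC(Cl)=O
Why: cuprate conjugate addition installs the second C4 methyl and gives the C1 enolate regiospecifically, and cold O-acylation (before any 1,4 O-to-O silyl shift) should give the enol carbonate.

Step 3
Reactants: 4 allyl 2-[(tert-butyldimethylsilyl)oxy]-3,3-dimethylcyclopent-1-en-1-yl carbonate
Product: 5 (R)-2-allyl-2-[(tert-butyldimethylsilyl)oxy]-3,3-dimethylcyclopentan-1-one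
Conditions: Pd2(dba)3 (2.5 mol %), ANDEN-phenyl Trost ligand (6 mol %), toluene, 23 °C
Reagents that add atoms: none
Why: decarboxylative asymmetric allylic alkylation (Tsuji–Trost type, zerovalent palladium): loss of CO2 gives an enolate/π-allyl ion pair that recombines at C5 in the chiral pocket, the ligand enantiomer being the one that delivers the R centre.

Step 4
Reactants: 5 (R)-2-allyl-2-[(tert-butyldimethylsilyl)oxy]-3,3-dimethylcyclopentan-1-one
Product: 6 (1R,2R)-2-allyl-1-[(E)-but-2-en-2-yl]-2-[(tert-butyldimethylsilyl)oxy]-3,3-dimethylcyclopentan-1-ol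
Conditions: (E)-2-bromobut-2-ene, t-BuLi (2 equiv), Et2O, −78 °C; then 5, THF, −78 °C; AcOH quench at −78 °C
Reagents that add atoms: (Z)-but-2-en-2-yllithium (from (E)-2-bromobut-2-ene with retention), [Li]/C(C)=C/C
Why: 1,2-addition of an alkenyllithium under non-chelating conditions; Felkin–Anh attack anti to the bulky, poorly coordinating silyloxy group should place the alkenyl group cis to allyl (hydroxyl cis to OTBS), and the cold quench avoids 1,2-silyl migration.

Step 5
Reactants: 6 (1R,2R)-2-allyl-1-[(E)-but-2-en-2-yl]-2-[(tert-butyldimethylsilyl)oxy]-3,3-dimethylcyclopentan-1-ol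
Product: 7 (1R,2R)-2-allyl-2-[(tert-butyldimethylsilyl)oxy]-1-[(2R,3S)-2,3-dimethyloxiran-2-yl]-3,3-dimethylcyclopentan-1-ol
Conditions: VO(acac)2 (5 mol %), t-BuOOH, CH2Cl2, 0 °C
Reagents that add atoms: tert-butyl hydroperoxide, CC(C)(C)OO
Why: hydroxyl-directed vanadium-catalysed epoxidation touches only the allylic alkene; in the reactive rotamer the C10 methyl lies over the C2 methylene and not the quaternary C5 (A1,2 strain), so oxygen should be delivered to the face anti to C5.

Step 6
Reactants: 7 (1R,2R)-2-allyl-2-[(tert-butyldimethylsilyl)oxy]-1-[(2R,3S)-2,3-dimethyloxiran-2-yl]-3,3-dimethylcyclopentan-1-ol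
Product: 9 (1S)-1-[(1R,2R,6S)-2-allyl-2-[(tert-butyldimethylsilyl)oxy]-6-hydroxy-1,3,3-trimethylcyclohexyl]ethyl acetate, via β-hydroxy ketone 8 (not isolated)
Conditions: SmI2 (30 mol %), MeCHO (4 equiv), THF/ClCH2CH2Cl, 0 → 23 °C
Reagents that add atoms: acetaldehyde, CC=O
Why: Trivalent samarium formed in situ binds the oxirane oxygen, the tertiary C10–O bond ionises while the anti-periplanar ring bond C1–C5 migrates to C10 (semipinacol rearrangement of a 2,3-epoxy alcohol, type 3), and the samarium aldolate 8 adds to acetaldehyde and passes the hemiacetal hydride to C1 through a chair six-membered transition state (Evans–Tishchenko reduction). The closest known reaction type is the samarium-catalysed tandem semipinacol rearrangement/Tishchenko reduction of α-hydroxy epoxides. Ring A is closed by a one-carbon ring expansion, a suprafacial 1,2-alkyl shift that turns the cyclopentanol into the cyclohexanone, not by an end-to-end cyclisation. C10 is set by inversion at the oxirane carbon with retention at migrating C5, so the trans relation of the C5 oxygen and the C10 methyl follows from the epoxide configuration; C1 is set anti to the C9 oxygen by the internal hydride delivery (1α-OH), C9 itself coming from the E alkene. The step needs C5 and not C2 to migrate and C10 and not C9 to ionise: C5 is the more substituted, oxygen-bearing carbon and already lies anti to the oxirane C–O bond (the oxygen was delivered anti to C5), and C10 is the tertiary oxirane carbon. Hydride transfer must also outrun retro-aldol cleavage of 8, which excess aldehyde and the intramolecular chair transition state should favour.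

Step 7
Reactants: 9 (1S)-1-[(1R,2R,6S)-2-allyl-2-[(tert-butyldimethylsilyl)oxy]-6-hydroxy-1,3,3-trimethylcyclohexyl]ethyl acetate
Product: 11 1α,5α-O-isopropylidene acetal of the C1/C5 diol (2,4-dioxabicyclo[3.3.1]nonane; 5-allyl; 10β-methyl; (9S)-acetate kept), via diol 10 (not isolated)
Conditions: HF·pyridine, THF, 0 → 40 °C; then Me2C(OMe)2, CSA (cat.), acetone, 23 °C
Reagents that add atoms: 2,2-dimethoxypropane, COC(C)(C)OC
Why: fluoride desilylation of the tertiary silyl ether followed by acetalisation of the syn-1,3-diaxial C1/C5 diol should mask both oxygens and lock ring A in the chair with C6 and C9 equatorial.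

Step 8
Reactants: 11 1α,5α-O-isopropylidene acetal with (9S)-acetate
Product: 12 the corresponding (9S)-alcohol (1α,5α-O-isopropylidene; 5-allyl; 10β-methyl; 10-(1-hydroxyethyl))
Conditions: K2CO3, MeOH, 23 °C
Reagents that add atoms: none
Why: base-catalysed methanolysis (transesterification) removes the acetate while the acetal is inert to base.

Step 9
Reactants: 12 the (9S)-alcohol
Product: 13 10-acetyl-5-allyl-1α,5α-(isopropylidenedioxy)-4,4,10β-trimethylcyclohexane (ring A with C9 as methyl ketone)
Conditions: Dess–Martin periodinane, NaHCO3, CH2Cl2, 23 °C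
Reagents that add atoms: none
Why: Dess–Martin oxidation of the only free hydroxyl gives the C9 ketone; the C9 stereocentre has done its work and is deleted.

Step 10
Reactants: 13 10-acetyl-5-allyl-1α,5α-(isopropylidenedioxy)-4,4,10β-trimethylcyclohexane
Product: 14 10-acetyl-1α,5α-(isopropylidenedioxy)-4,4,10β-trimethyl-5-(2-oxopropyl)cyclohexane
Conditions: PdCl2 (10 mol %), CuCl (1 equiv), O2 (1 atm), DMF/H2O 7:1, 23 °C
Reagents that add atoms: dioxygen, O=O
Why: Tsuji–Wacker oxidation of the terminal alkene (Markovnikov hydroxypalladation, the oxygen atom passing through water) should give the C7 methyl ketone.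

Step 11
Reactants: 14 10-acetyl-1α,5α-(isopropylidenedioxy)-4,4,10β-trimethyl-5-(2-oxopropyl)cyclohexane
Product: 15 trans-fused A/B enone: 1α,5α-(isopropylidenedioxy)-4,4,9,10β-tetramethyl-7-oxo-8(9)-ene
Conditions: pyrrolidine (0.5 equiv), AcOH (0.5 equiv), toluene, 60 °C
Reagents that add atoms: none
Why: intramolecular aldol condensation via the enamine of the less hindered C7 ketone, whose C8 terminus attacks the neopentyl C9 ketone (6-enolexo-exo-trig) and dehydrates; ring B should close trans because the acetal holds C6 and C9 equatorial.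

Step 12
Reactants: 15 trans-fused A/B enone
Product: 16 its 11-bromo derivative (9-bromomethyl enone)
Conditions: NBS, AIBN (cat.), K2CO3, PhCF3, 80 °C
Reagents that add atoms: N-bromosuccinimide, O=C1CCC(=O)N1Br
Why: Wohl–Ziegler bromination at C11, the only allylic C–H (C10 is quaternary), gives the γ-bromo enone.

Step 13
Reactants: 17 dimethyl (R)-malate
Product: 18 dimethyl (2R,3S)-3-allyl-2-hydroxybutanedioate
Conditions: LiN(SiMe3)2 (2.1 equiv), THF, −78 → −20 °C; allyl bromide, −78 → −10 °C; AcOH
Reagents that add atoms: allyl bromide, C=CCBr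
Why: Fráter–Seebach alkylation: the chelated alkoxide–enolate dianion is allylated anti to the C2 oxygen.

Step 14
Reactants: 16 the 9-bromomethyl enone; 18 dimethyl (2R,3S)-3-allyl-2-hydroxybutanedioate
Product: 19 dimethyl (2R,3S)-3-allyl-2-hydroxy-3-[(enone C9)methyl]butanedioate (C11–C13 bond; C13 quaternary; C14 carbinol)
Conditions: 18 (1.6 equiv), LiN(SiMe3)2 (3.4 equiv), THF, −78 °C; then 16, −78 → −40 °C; AcOH
Reagents that add atoms: none
Why: second Fráter–Seebach alkylation: the tetrasubstituted enolate again reacts anti to the alkoxide, so C11 takes the place first held by allyl and fixes quaternary C13, while SN2 at the very reactive γ-bromo enone should outrun proton transfer at −78 °C.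

Step 15
Reactants: 19 the C14 carbinol
Product: 20 its C14 trifluoromethanesulfonate
Conditions: Tf2O, 2,6-lutidine, CH2Cl2, −78 °C
Reagents that add atoms: trifluoromethanesulfonic anhydride, O=S(=O)(OS(=O)(=O)C(F)(F)F)C(F)(F)F
Why: O-sulfonylation of the α-hydroxy ester with retention at C14; an α-carbonyl triflate does not ionise and is kept for SN2.

Step 16
Reactants: 20 the C14 triflate
Product: 22 tricyclic keto diester (ring C closed: 13β-allyl; 13α- and 14β-CO2Me; 7-oxo; 8βH; 9αH; 1α,5α-O-isopropylidene), via silyl enol ether 21 (not isolated)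
Conditions: Et3SiH, RhCl(PPh3)3 (2 mol %), THF, 40 °C; then (Me2N)3S(Me3SiF2), THF, −40 → 0 °C
Reagents that add atoms: none
Why: 1,4-hydrosilylation delivers hydrogen to C9 from the α face (anti to the C10 methyl) and gives the C7/C8 silyl enol ether regiospecifically; fluoride then frees the enolate, which should close ring C by 5-exo-tet SN2 on the triflate with inversion at C14, bonding at the α face of C8 (β face blocked 1,3 by the C10 methyl) to give the trans B/C fusion.

Step 17
Reactants: 22 tricyclic keto diester acetonide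
Product: 23 the 1α,5α-diol keto diester
Conditions: AcOH/H2O 4:1, 40 °C
Reagents that add atoms: none
Why: mild acid hydrolysis of the isopropylidene acetal frees both hydroxyls; esters and the allyl group are inert.

Step 18
Reactants: 23 the 1α,5α-diol keto diester
Product: 24 the 1α,5α,7β-triol diester
Conditions: Me4NBH(OAc)3, MeCN/AcOH, −30 °C
Reagents that add atoms: none
Why: Evans–Saksena hydroxyl-directed reduction: boron bound to the axial C5 oxygen delivers hydride to the α face of C7 through a chair transition state, giving the 5,7-anti diol (equatorial 7β-OH).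

Step 19
Reactants: 24 the 1α,5α,7β-triol diester
Product: 25 the 1α,7β-diacetate (5α-OH free)
Conditions: Ac2O, DMAP, Et3N, CH2Cl2, 23 °C
Reagents that add atoms: acetic anhydride, CC(=O)OC(C)=O
Why: DMAP-catalysed acylation esterifies the two secondary hydroxyls while the tertiary C5 hydroxyl stays free.

Step 20
Reactants: 25 the 1α,7β-diacetate
Product: 27 spiro lactol (C12 lactone closed onto C16 hemiacetal; C17 methyl ester kept), via aldehyde 26 (not isolated)
Conditions: O3, CH2Cl2/MeOH, −78 °C; Me2S; then 1 M HCl, THF, 23 °C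
Reagents that add atoms: ozone, [O-][O+]=O; water, O
Why: ozonolysis of the allyl group gives the C16 aldehyde, whose hydrate should lactonise onto the geminal C12 ester (5-exo-trig, helped by the quaternary C13) with loss of methanol to the five-membered pseudo-acid.

Step 21
Reactants: 27 spiro lactol
Product: 28 spiro enol lactone (C15=C16)
Conditions: MsCl (1.2 equiv), Et3N, CH2Cl2, −20 → 23 °C
Reagents that add atoms: none
Why: sulfonylation of the lactol hydroxyl and base-induced elimination across C15–C16 (lactol dehydration) gives the enol lactone, which cannot move into conjugation because C13 is quaternary.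

Step 22
Reactants: 28 spiro enol lactone
Product: 29 trans bromo lactol (15-bromo; 16-hydroxy)
Conditions: NBS, THF/H2O 4:1, 0 °C
Reagents that add atoms: N-bromosuccinimide, O=C1CCC(=O)N1Br; water, O
Why: bromohydrin formation on the enol-ester alkene: bromonium should form on the face away from the C14 ester (the C11 side) and water open it at acyloxy-stabilised C16 trans to bromine.

Step 23
Reactants: 29 trans bromo lactol
Product: 30 spirocaesalmin
Conditions: Ag2O, 4 Å MS, CH2Cl2, 23 °C, dark
Reagents that add atoms: none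
Why: silver-assisted intramolecular Williamson closure: the C16 oxygen displaces bromide at C15 with inversion, placing the oxirane on the face syn to C14, the face that direct epoxidation of 28 would avoid.

**Compound list**

1 | 2-hydroxy-3-methylcyclopent-2-en-1-one (cyclotene) | CC1=C(O)C(=O)CC1 | starting material
2 | 2-[(tert-butyldimethylsilyl)oxy]-3-methylcyclopent-2-en-1-one | CC1=C(O[Si](C)(C)C(C)(C)C)C(=O)CC1 | intermediate
3 | lithium 2-[(tert-butyldimethylsilyl)oxy]-3,3-dimethylcyclopent-1-en-1-olate | [Li+].[O-]C1=C(O[Si](C)(C)C(C)(C)C)C(C)(C)CC1 | intermediate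
4 | allyl 2-[(tert-butyldimethylsilyl)oxy]-3,3-dimethylcyclopent-1-en-1-yl carbonate | C=CCOC(=O)OC1=C(O[Si](C)(C)C(C)(C)C)C(C)(C)CC1 | intermediate
5 | (R)-2-allyl-2-[(tert-butyldimethylsilyl)oxy]-3,3-dimethylcyclopentan-1-one | O=C1CCC(C)(C)[C@@]1(CC=C)O[Si](C)(C)C(C)(C)C | intermediate
6 | (1R,2R)-2-allyl-1-[(E)-but-2-en-2-yl]-2-[(tert-butyldimethylsilyl)oxy]-3,3-dimethylcyclopentan-1-ol | O[C@@]1(/C(C)=C/C)CCC(C)(C)[C@@]1(CC=C)O[Si](C)(C)C(C)(C)C | intermediate
7 | (1R,2R)-2-allyl-2-[(tert-butyldimethylsilyl)oxy]-1-[(2R,3S)-2,3-dimethyloxiran-2-yl]-3,3-dimethylcyclopentan-1-ol | O[C@@]1([C@]2(C)O[C@H]2C)CCC(C)(C)[C@@]1(CC=C)O[Si](C)(C)C(C)(C)C | intermediate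
8 | (2R,3R)-3-allyl-3-[(tert-butyldimethylsilyl)oxy]-2-[(1S)-1-hydroxyethyl]-2,4,4-trimethylcyclohexan-1-one | O=C1CCC(C)(C)[C@@](CC=C)(O[Si](C)(C)C(C)(C)C)[C@@]1(C)[C@H](C)O | intermediate
9 | (1S)-1-[(1R,2R,6S)-2-allyl-2-[(tert-butyldimethylsilyl)oxy]-6-hydroxy-1,3,3-trimethylcyclohexyl]ethyl acetate (1α-OH, 5α-OTBS, 10β-Me) | O[C@H]1CCC(C)(C)[C@@](CC=C)(O[Si](C)(C)C(C)(C)C)[C@@]1(C)[C@H](C)OC(C)=O | intermediate
10 | (1S)-1-[(1R,2R,6S)-2-allyl-2,6-dihydroxy-1,3,3-trimethylcyclohexyl]ethyl acetate | O[C@H]1CCC(C)(C)[C@@](CC=C)(O)[C@@]1(C)[C@H](C)OC(C)=O | intermediate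
11 | 1α,5α-O-isopropylidene acetal of 10: (1S)-1-[1-allyl-3,3,8,8,9-pentamethyl-2,4-dioxabicyclo[3.3.1]nonan-9-yl]ethyl acetate | CC1(C)O[C@H]2CCC(C)(C)[C@@](CC=C)(O1)[C@@]2(C)[C@H](C)OC(C)=O | intermediate
12 | (9S)-alcohol of 11: (1S)-1-[1-allyl-3,3,8,8,9-pentamethyl-2,4-dioxabicyclo[3.3.1]nonan-9-yl]ethan-1-ol | CC1(C)O[C@H]2CCC(C)(C)[C@@](CC=C)(O1)[C@@]2(C)[C@H](C)O | intermediate
13 | C9 methyl ketone: 1-[1-allyl-3,3,8,8,9-pentamethyl-2,4-dioxabicyclo[3.3.1]nonan-9-yl]ethan-1-one (10-acetyl, 5-allyl, 1α,5α-acetonide) | CC1(C)O[C@H]2CCC(C)(C)[C@@](CC=C)(O1)[C@@]2(C)C(C)=O | intermediate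
14 | diketone: 10-acetyl-5-(2-oxopropyl) ring A acetonide | CC1(C)O[C@H]2CCC(C)(C)[C@@](CC(C)=O)(O1)[C@@]2(C)C(C)=O | intermediate
15 | trans-fused A/B enone: 1α,5α-(isopropylidenedioxy)-4,4,9,10β-tetramethyl-7-oxo-8(9)-ene | CC1(C)O[C@H]2CCC(C)(C)[C@]3(O1)CC(=O)C=C(C)[C@@]23C | intermediate
16 | 9-(bromomethyl) enone (11-bromo-15) | CC1(C)O[C@H]2CCC(C)(C)[C@]3(O1)CC(=O)C=C(CBr)[C@@]23C | intermediate
17 | dimethyl (R)-malate | COC(=O)[C@H](O)CC(=O)OC | starting material
18 | dimethyl (2R,3S)-3-allyl-2-hydroxybutanedioate | COC(=O)[C@H](O)[C@H](CC=C)C(=O)OC | intermediate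
19 | dimethyl (2R,3S)-3-allyl-2-hydroxy-3-[(enone C9)methyl]butanedioate (C13 quaternary, C14 carbinol) | CC1(C)O[C@H]2CCC(C)(C)[C@]3(O1)CC(=O)C=C(C[C@](CC=C)(C(=O)OC)[C@@H](O)C(=O)OC)[C@@]23C | intermediate
20 | C14 trifluoromethanesulfonate of 19 | CC1(C)O[C@H]2CCC(C)(C)[C@]3(O1)CC(=O)C=C(C[C@](CC=C)(C(=O)OC)[C@@H](OS(=O)(=O)C(F)(F)F)C(=O)OC)[C@@]23C | intermediate
21 | C7 triethylsilyl enol ether (7(8)-ene, 9αH) of reduced 20 | CC1(C)O[C@H]2CCC(C)(C)[C@]3(O1)CC(O[Si](CC)(CC)CC)=C[C@H](C[C@](CC=C)(C(=O)OC)[C@@H](OS(=O)(=O)C(F)(F)F)C(=O)OC)[C@@]23C | intermediate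
22 | tricyclic keto diester: 13β-allyl, 13α-CO2Me, 14β-CO2Me, 7-oxo, 8βH, 9αH, 1α,5α-O-isopropylidene | COC(=O)[C@H]1[C@@H]2C(=O)C[C@@]3(O4)C(C)(C)CC[C@H](OC4(C)C)[C@]3(C)[C@H]2C[C@]1(CC=C)C(=O)OC | intermediate
23 | 1α,5α-dihydroxy-7-oxo diester | COC(=O)[C@H]1[C@@H]2C(=O)C[C@@]3(O)C(C)(C)CC[C@H](O)[C@]3(C)[C@H]2C[C@]1(CC=C)C(=O)OC | intermediate
24 | 1α,5α,7β-trihydroxy diester | COC(=O)[C@H]1[C@@H]2[C@@H](O)C[C@@]3(O)C(C)(C)CC[C@H](O)[C@]3(C)[C@H]2C[C@]1(CC=C)C(=O)OC | intermediate
25 | 1α,7β-diacetoxy-5α-hydroxy diester | COC(=O)[C@H]1[C@@H]2[C@@H](OC(C)=O)C[C@@]3(O)C(C)(C)CC[C@H](OC(C)=O)[C@]3(C)[C@H]2C[C@]1(CC=C)C(=O)OC | intermediate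
26 | C16 aldehyde (13β-(2-oxoethyl)) | COC(=O)[C@H]1[C@@H]2[C@@H](OC(C)=O)C[C@@]3(O)C(C)(C)CC[C@H](OC(C)=O)[C@]3(C)[C@H]2C[C@]1(CC=O)C(=O)OC | intermediate
27 | spiro lactol (16-hydroxy γ-lactone, C16 epimers) | COC(=O)[C@H]1[C@@H]2[C@@H](OC(C)=O)C[C@@]3(O)C(C)(C)CC[C@H](OC(C)=O)[C@]3(C)[C@H]2C[C@]12C(=O)OC(O)C2 | intermediate
28 | spiro enol lactone (15,16-ene) | COC(=O)[C@H]1[C@@H]2[C@@H](OC(C)=O)C[C@@]3(O)C(C)(C)CC[C@H](OC(C)=O)[C@]3(C)[C@H]2C[C@]12C(=O)OC=C2 | intermediate
29 | trans 15-bromo-16-hydroxy lactone | COC(=O)[C@H]1[C@@H]2[C@@H](OC(C)=O)C[C@@]3(O)C(C)(C)CC[C@H](OC(C)=O)[C@]3(C)[C@H]2C[C@]12C(=O)O[C@H](O)[C@H]2Br | intermediate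
30 | spirocaesalmin | COC(=O)[C@H]1[C@@H]2[C@@H](OC(C)=O)C[C@@]3(O)C(C)(C)CC[C@H](OC(C)=O)[C@]3(C)[C@H]2C[C@]12C(=O)O[C@@H]1O[C@@H]12 | target

**Count and risks**

Total steps: 23. Longest linear sequence: 22 (steps 1–12 and 14–23; step 13 is the one-step branch).

Steps most likely to fail:

1. Step 16. The fluoride-freed enolate may transfer a proton to the C6 side and eliminate the C5 oxygen, or fail to displace the neopentyl-type triflate. The fallback sets out from 19 and returns at 22. The C14 carbinol of 19 is oxidised (Dess–Martin periodinane) to α-keto ester F1. Treatment with [(Ph3P)CuH]6 (toluene, −40 → 0 °C) reduces the enone in a conjugate sense, and the copper enolate adds to the activated C14 ketone (reductive aldol cyclisation) to give ring-C tertiary α-hydroxy ester F2. Acylation with methyl chlorooxoacetate/DMAP gives tertiary methyl oxalate F3, which is deoxygenated with Bu3SnH/AIBN (Barton-type radical deoxygenation). C14 and C8, both epimerisable, are then equilibrated with DBU to the trans diester and trans ring fusion of 22.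

2. Step 14. The basic dianion may enolise the bromo enone or add to its carbonyl instead of alkylating. The fallback sets out from 16 and returns at 19. Luche reduction of 16 (NaBH4, CeCl3·7H2O, MeOH, −78 °C) gives bromo allylic alcohol F4, which is silylated (TBSOTf, 2,6-lutidine) to allylic bromide F5, now free of acidic or electrophilic carbonyl groups. The dianion of 18 is alkylated with F5 under the same conditions to give silyl ether F6. Desilylation (Bu4NF, AcOH) gives diol F7, and MnO2 oxidises only the allylic C7 alcohol to give 19.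

3. Step 6. The aldol-type intermediate may cleave by retro-aldol reaction, or the silyl ether may move, before hydride transfer, so that shift and reduction do not mesh in one flask. The fallback sets out from 7 and returns at 9. The tertiary hydroxyl of 7 is silylated (TMSOTf, 2,6-lutidine) to epoxy silyl ether F8. Rearrangement with methylaluminium bis(4-bromo-2,6-di-tert-butylphenoxide) (toluene, −78 °C; epoxy silyl ether rearrangement) moves silicon onto the C9 oxygen as the ring expands, giving β-silyloxy ketone F9, which cannot undergo retro-aldol cleavage. K2CO3/MeOH then frees 8, which is isolated here and reduced in a separate Evans–Tishchenko step (SmI2, MeCHO, THF, −10 °C) to 9.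

Further compounds
F1 | step 16 | C14 α-keto ester of 19 (dimethyl 2-allyl-2-[(enone C9)methyl]-3-oxobutanedioate) | CC1(C)O[C@H]2CCC(C)(C)[C@]3(O1)CC(=O)C=C(C[C@](CC=C)(C(=O)OC)C(=O)C(=O)OC)[C@@]23C
F2 | step 16 | ring-C tertiary 14-hydroxy keto diester (C14 unassigned) | COC(=O)C1(O)[C@@H]2C(=O)C[C@@]3(O4)C(C)(C)CC[C@H](OC4(C)C)[C@]3(C)[C@H]2C[C@]1(CC=C)C(=O)OC
F3 | step 16 | 14-O-methyl oxalate of F2 | COC(=O)C1(OC(=O)C(=O)OC)[C@@H]2C(=O)C[C@@]3(O4)C(C)(C)CC[C@H](OC4(C)C)[C@]3(C)[C@H]2C[C@]1(CC=C)C(=O)OC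
F4 | step 14 | 9-(bromomethyl) allylic C7 alcohol (C7 unassigned) | CC1(C)O[C@H]2CCC(C)(C)[C@]3(O1)CC(O)C=C(CBr)[C@@]23C
F5 | step 14 | C7 tert-butyldimethylsilyl ether of F4 | CC1(C)O[C@H]2CCC(C)(C)[C@]3(O1)CC(O[Si](C)(C)C(C)(C)C)C=C(CBr)[C@@]23C
F6 | step 14 | malate alkylation product of F5 (C7 silyl ether) | CC1(C)O[C@H]2CCC(C)(C)[C@]3(O1)CC(O[Si](C)(C)C(C)(C)C)C=C(C[C@](CC=C)(C(=O)OC)[C@@H](O)C(=O)OC)[C@@]23C
F7 | step 14 | C7,C14 diol from F6 | CC1(C)O[C@H]2CCC(C)(C)[C@]3(O1)CC(O)C=C(C[C@](CC=C)(C(=O)OC)[C@@H](O)C(=O)OC)[C@@]23C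
F8 | step 6 | trimethylsilyl ether of epoxy alcohol 7 | C[Si](C)(C)O[C@@]1([C@]2(C)O[C@H]2C)CCC(C)(C)[C@@]1(CC=C)O[Si](C)(C)C(C)(C)C
F9 | step 6 | C9 trimethylsilyl ether of β-hydroxy ketone 8 | O=C1CCC(C)(C)[C@@](CC=C)(O[Si](C)(C)C(C)(C)C)[C@@]1(C)[C@H](C)O[Si](C)(C)C
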